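**Plan**

- Cuts: (1) the enone Cα=Cβ bond (aldol condensation); (2) O1–C2 of the dihydrofuran, giving a C7a phenoxide and a 2,3-epoxy alcohol, which is the Payne isomer of a cis-1,2-epoxy tertiary carbinol; (3) the epoxide oxygen (Z-alkene); (4) the aryl–C(sp) bond (3-iodoresacetophenone + 2-methylbut-3-yn-2-ol).
- Forward: the benzene ring is bought; iodination, differentiation of the two phenols, Sonogashira coupling, semi-hydrogenation and epoxidation build the open-chain precursor; one base/fluoride operation closes the dihydrofuran, the only ring made and the last of the skeleton; the cinnamoyl chain is joined afterwards and the two allyl ethers fall last.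
- Enabling feature: C3(OH)–C2(O1)–C(CH3)2OH are three adjacent oxygen-bearing carbons with the ring oxygen on the middle one, i.e. a masked 2,3-epoxy alcohol (Payne triad). O1 sits on C7a, ortho to C3a, so its phenoxide reaches C2 in a 5-exo opening only after the epoxide has moved from C3–C2 to C2–CMe2.
- Stereochemistry: both centres come from one ligand-controlled epoxidation of an achiral Z-alkene and are relayed stereospecifically by the cascade (C3 keeps its C–O bond; C2 is inverted twice), which turns the cis-epoxide into the trans-(2S,3S) ring.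

Key step: step 7

Remark: the target SMILES is read as the trans-(2S,3S) isomer with the free phenol ortho to the carbonyl. The sense of induction of the step-6 catalyst for this Z-configured tertiary allylic alcohol cannot be assigned safely by analogy, so the ligand antipode is the one that gives 8, to be confirmed by correlation at 11.

**Route**

Step 1
Reactants: 1 1-(2,4-dihydroxyphenyl)ethanone
Product: 2 1-(2,4-dihydroxy-3-iodophenyl)ethanone
Conditions: I2 (0.4 equiv), HIO3 (0.2 equiv), EtOH–H2O, rt
Reagents that add atoms: iodine, II; iodic acid, O[I](=O)=O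
Why: Electrophilic aromatic iodination (I+ from I2/HIO3) should take place at C3, the ring carbon flanked by the two hydroxyl groups and the most nucleophilic position of this resorcinol ketone.

Step 2
Reactants: 2 1-(2,4-dihydroxy-3-iodophenyl)ethanone
Product: 3 1-{4-[(tert-butyldimethylsilyl)oxy]-2-hydroxy-3-iodophenyl}ethanone
Conditions: TBSCl (1.1 equiv), imidazole, DMF, 0 °C → rt
Reagents that add atoms: tert-butyldimethylsilyl chloride, CC(C)(C)[Si](C)(C)Cl
Why: Silyl ether formation should be selective for the 4-OH because the 2-OH is held in a hydrogen bond to the acetyl carbonyl, and it marks the oxygen that becomes O1 as the only one that fluoride will uncover later.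

Step 3
Reactants: 3 1-{4-[(tert-butyldimethylsilyl)oxy]-2-hydroxy-3-iodophenyl}ethanone
Product: 4 1-{2-(allyloxy)-4-[(tert-butyldimethylsilyl)oxy]-3-iodophenyl}ethanone
Conditions: allyl alcohol, PPh3, DIAD, THF, 0 °C → rt
Reagents that add atoms: prop-2-en-1-ol (allyl alcohol), C=CCO
Why: Mitsunobu etherification alkylates the remaining, hydrogen-bonded phenol under neutral conditions that leave the aryl silyl ether intact; the allyl ether keeps this oxygen out of the later ring closure and out of the alkyne chemistry.

Step 4
Reactants: 4 1-{2-(allyloxy)-4-[(tert-butyldimethylsilyl)oxy]-3-iodophenyl}ethanone; 5 2-methylbut-3-yn-2-ol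
Product: 6 1-{2-(allyloxy)-4-[(tert-butyldimethylsilyl)oxy]-3-(3-hydroxy-3-methylbut-1-yn-1-yl)phenyl}ethanone
Conditions: PdCl2(PPh3)2 (3 mol %), CuI (5 mol %), Et3N, THF, 50 °C
Reagents that add atoms: none
Why: Sonogashira coupling joins the aryl iodide to the terminal alkyne and brings in all five side-chain carbons with the tertiary hydroxyl already in place, both flanking phenols being masked so that cycloisomerisation to a benzofuran cannot occur.

Step 5
Reactants: 6 1-{2-(allyloxy)-4-[(tert-butyldimethylsilyl)oxy]-3-(3-hydroxy-3-methylbut-1-yn-1-yl)phenyl}ethanone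
Product: 7 1-{2-(allyloxy)-4-[(tert-butyldimethylsilyl)oxy]-3-[(1Z)-3-hydroxy-3-methylbut-1-en-1-yl]phenyl}ethanone
Conditions: H2 (1 atm), Lindlar catalyst (Pd/CaCO3, Pb-poisoned), quinoline, EtOAc, rt, stopped after 1 equiv H2
Reagents that add atoms: none
Why: Lindlar semi-hydrogenation adds H2 syn on lead-poisoned palladium to give the Z-alkene, the alkyne being adsorbed much more strongly than the product alkene or the allyl ether, which is why the uptake is stopped at one equivalent.

Step 6
Reactants: 7 1-{2-(allyloxy)-4-[(tert-butyldimethylsilyl)oxy]-3-[(1Z)-3-hydroxy-3-methylbut-1-en-1-yl]phenyl}ethanone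
Product: 8 1-{2-(allyloxy)-4-[(tert-butyldimethylsilyl)oxy]-3-[(2S,3S)-3-(2-hydroxypropan-2-yl)oxiran-2-yl]phenyl}ethanone
Conditions: Hf(Ot-Bu)4 (10 mol %), chiral cyclohexane-1,2-diamine-derived bishydroxamic acid ligand (11 mol %), cumene hydroperoxide (1.5 equiv), DMPU, 4 Å MS, toluene, 0 °C; crude product passed through basic alumina
Reagents that add atoms: cumene hydroperoxide, CC(C)(OO)c1ccccc1
Why: Hydroxyl-directed asymmetric epoxidation of a tertiary allylic alcohol (bishydroxamic acid–Hf(IV) alkylperoxide complex, the catalyst class that accepts tertiary allylic alcohols) should transfer oxygen within the metal alkoxide stereospecifically to give the cis-epoxide, the ligand antipode fixing the face so that both future ring stereocentres are set as (2S,3S) in this one step, while the allyl ether, which has no directing hydroxyl, is left alone.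

Step 7
Reactants: 8 1-{2-(allyloxy)-4-[(tert-butyldimethylsilyl)oxy]-3-[(2S,3S)-3-(2-hydroxypropan-2-yl)oxiran-2-yl]phenyl}ethanone
Product: 11 1-[(2S,3S)-4-(allyloxy)-3-hydroxy-2-(2-hydroxypropan-2-yl)-2,3-dihydro-1-benzofuran-5-yl]ethanone, via silyl-protected 2,3-epoxy alcohol 9 (not isolated), via phenol 2,3-epoxy alcohol 10 (not isolated)
Conditions: NaH (1.2 equiv), THF, 0 °C → rt; then TBAF (1.5 equiv), 0 °C → rt; aq. NH4Cl
Reagents that add atoms: none
Why: Sodium hydride forms the tertiary alkoxide, which attacks the adjacent epoxide carbon C2 from the rear (Payne rearrangement) to give the 2,3-epoxy alcohol 9 with the benzylic oxygen set free; fluoride then uncovers the phenoxide at the future C7a (10), which opens the new trisubstituted epoxide at C2 and so forms O1–C2 while the epoxide oxygen becomes the tertiary hydroxyl. The closest known reaction types are the Payne rearrangement with in situ capture of the rearranged epoxy alcohol and the base-mediated cyclisation of o-(2,3-epoxy-3-methylbutyl)phenols to 2-(2-hydroxypropan-2-yl)-2,3-dihydrobenzofurans. The transient oxirane closes 3-exo-tet and the dihydrofuran closes 5-exo-tet; direct attack of the phenoxide on 8 would place both epoxide carbons inside the forming five-membered ring (5-endo) and 6-endo attack on 10 would need SN2 at the quaternary carbon, so neither should compete under basic conditions. No stereocentre is made from nothing: C3 keeps its C–O bond throughout (retention, S) and C2 undergoes two successive SN2 inversions (net retention, S), so the cis-epoxide is translated into the trans-2,3-disubstituted ring. The step needs (i) selection between the two phenolic oxygens, secured because only the one para to the acetyl group is unmasked while the other stays an allyl ether, and (ii) that the phenoxide does not meet the benzylic epoxide before rearrangement (quinone-methide-type C–O cleavage would scramble C3), secured by running the Payne step first and helped by the para-acetyl group, which makes this phenoxide a poor π-donor; an O-to-O silyl shift from the aryl ether to the new benzylic alkoxide would only unmask the same phenoxide early and is harmless, since fluoride removes any silyl group at the end.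

Step 8
Reactants: 11 1-[(2S,3S)-4-(allyloxy)-3-hydroxy-2-(2-hydroxypropan-2-yl)-2,3-dihydro-1-benzofuran-5-yl]ethanone; 12 4-(allyloxy)benzaldehyde
Product: 14 (2E)-1-[(2S,3S)-4-(allyloxy)-3-hydroxy-2-(2-hydroxypropan-2-yl)-2,3-dihydro-1-benzofuran-5-yl]-3-[4-(allyloxy)phenyl]prop-2-en-1-one, via aldol adduct 13 (not isolated)
Conditions: KOH (aq., 5 equiv), EtOH, rt
Reagents that add atoms: none
Why: Claisen–Schmidt condensation (crossed aldol addition to the non-enolisable aldehyde, then E1cB dehydration of 13) gives the thermodynamically preferred E-enone, and neither ring stereocentre carries an acidic hydrogen nor is either alcohol a leaving group under hydroxide.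

Step 9
Reactants: 14 (2E)-1-[(2S,3S)-4-(allyloxy)-3-hydroxy-2-(2-hydroxypropan-2-yl)-2,3-dihydro-1-benzofuran-5-yl]-3-[4-(allyloxy)phenyl]prop-2-en-1-one
Product: 15 brosimacutin G [(2E)-1-[(2S,3S)-3,4-dihydroxy-2-(2-hydroxypropan-2-yl)-2,3-dihydro-1-benzofuran-5-yl]-3-(4-hydroxyphenyl)prop-2-en-1-one]
Conditions: Pd(PPh3)4 (5 mol %), K2CO3, MeOH, rt; neutralised to pH 6 with citrate buffer
Reagents that add atoms: none
Why: Tsuji–Trost-type deallylation (Pd(0) ionises both aryl allyl ethers to π-allyl complexes that are trapped by methoxide) frees the two phenols without acid, which matters because the benzylic 3-hydroxyl would dehydrate to the benzofuran under acidic deprotection, and the enone is inert to these conditions.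

**Compound list**

1 | 1-(2,4-dihydroxyphenyl)ethanone (2,4-dihydroxyacetophenone) | CC(=O)c1ccc(O)cc1O | starting material
2 | 1-(2,4-dihydroxy-3-iodophenyl)ethanone | CC(=O)c1ccc(O)c(I)c1O | intermediate
3 | 1-{4-[(tert-butyldimethylsilyl)oxy]-2-hydroxy-3-iodophenyl}ethanone | CC(=O)c1ccc(O[Si](C)(C)C(C)(C)C)c(I)c1O | intermediate
4 | 1-{2-(allyloxy)-4-[(tert-butyldimethylsilyl)oxy]-3-iodophenyl}ethanone | CC(=O)c1ccc(O[Si](C)(C)C(C)(C)C)c(I)c1OCC=C | intermediate
5 | 2-methylbut-3-yn-2-ol | CC(C)(O)C#C | starting material
6 | 1-{2-(allyloxy)-4-[(tert-butyldimethylsilyl)oxy]-3-(3-hydroxy-3-methylbut-1-yn-1-yl)phenyl}ethanone | CC(=O)c1ccc(O[Si](C)(C)C(C)(C)C)c(C#CC(C)(C)O)c1OCC=C | intermediate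
7 | 1-{2-(allyloxy)-4-[(tert-butyldimethylsilyl)oxy]-3-[(1Z)-3-hydroxy-3-methylbut-1-en-1-yl]phenyl}ethanone | CC(=O)c1ccc(O[Si](C)(C)C(C)(C)C)c(/C=C\C(C)(C)O)c1OCC=C | intermediate
8 | 1-{2-(allyloxy)-4-[(tert-butyldimethylsilyl)oxy]-3-[(2S,3S)-3-(2-hydroxypropan-2-yl)oxiran-2-yl]phenyl}ethanone (cis-epoxide) | CC(=O)c1ccc(O[Si](C)(C)C(C)(C)C)c([C@@H]2O[C@@H]2C(C)(C)O)c1OCC=C | intermediate
9 | 1-{2-(allyloxy)-4-[(tert-butyldimethylsilyl)oxy]-3-[(S)-[(2R)-3,3-dimethyloxiran-2-yl](hydroxy)methyl]phenyl}ethanone (threo; formed in the flask in step 7, not isolated) | CC(=O)c1ccc(O[Si](C)(C)C(C)(C)C)c([C@H](O)[C@H]2OC2(C)C)c1OCC=C | intermediate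
10 | 1-{2-(allyloxy)-3-[(S)-[(2R)-3,3-dimethyloxiran-2-yl](hydroxy)methyl]-4-hydroxyphenyl}ethanone (present as its phenoxide in step 7, not isolated) | CC(=O)c1ccc(O)c([C@H](O)[C@H]2OC2(C)C)c1OCC=C | intermediate
11 | 1-[(2S,3S)-4-(allyloxy)-3-hydroxy-2-(2-hydroxypropan-2-yl)-2,3-dihydro-1-benzofuran-5-yl]ethanone | CC(C)(O)[C@H]1Oc2ccc(C(C)=O)c(OCC=C)c2[C@@H]1O | intermediate
12 | 4-(allyloxy)benzaldehyde | C=CCOc1ccc(C=O)cc1 | starting material
13 | 1-[(2S,3S)-4-(allyloxy)-3-hydroxy-2-(2-hydroxypropan-2-yl)-2,3-dihydro-1-benzofuran-5-yl]-3-[4-(allyloxy)phenyl]-3-hydroxypropan-1-one (aldol adduct, both epimers at the new carbinol, not isolated) | CC(C)(O)[C@H]1Oc2ccc(C(=O)CC(O)c3ccc(OCC=C)cc3)c(OCC=C)c2[C@@H]1O | intermediate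
14 | (2E)-1-[(2S,3S)-4-(allyloxy)-3-hydroxy-2-(2-hydroxypropan-2-yl)-2,3-dihydro-1-benzofuran-5-yl]-3-[4-(allyloxy)phenyl]prop-2-en-1-one | CC(C)(O)[C@H]1Oc2ccc(C(=O)/C=C/c3ccc(OCC=C)cc3)c(OCC=C)c2[C@@H]1O | intermediate
15 | brosimacutin G, (2E)-1-[(2S,3S)-3,4-dihydroxy-2-(2-hydroxypropan-2-yl)-2,3-dihydro-1-benzofuran-5-yl]-3-(4-hydroxyphenyl)prop-2-en-1-one | CC(C)(O)[C@H]1Oc2ccc(C(=O)/C=C/c3ccc(O)cc3)c(O)c2[C@@H]1O | target

**Step count and risks**

Total steps: 9. Longest linear sequence: 9 steps (1 → 15); the other two bought compounds (5 and 12) enter directly.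

Step 6. The process at risk is the enantioface selection (and the rate) of oxygen transfer to a Z-alkene whose aryl group is twisted out of conjugation by two ortho substituents, together with acid-induced opening of the benzylic epoxide during isolation. The fallback sets out from 7 and comes back at 11. The epoxidation is run without asymmetric induction (VO(acac)2, t-BuOOH, CH2Cl2, 0 °C; hydroxyl-directed and cis-specific) to give the racemic cis-epoxide F1. The conditions of step 7 then give, through the racemic Payne epoxy alcohol F2 and the racemic phenol epoxy alcohol F3 (both in the flask), the racemic trans-diol F4. Lipase-catalysed transesterification of the secondary benzylic hydroxyl (immobilised Candida antarctica lipase B, vinyl acetate, MTBE, 30 °C) is expected, by the usual empirical preference of lipases for benzo-fused secondary carbinols, to acylate the (2S,3S)-enantiomer to the acetate F5. F5 is separated from the unreacted (2R,3R)-diol and methanolysed (K2CO3, MeOH) to 11.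

Step 7. The processes at risk are unmasking of the phenoxide while the benzylic epoxide is still present (C–O heterolysis toward a quinone methide, with loss of configuration at the future C3), direct attack on the unrearranged epoxide (which would give the cis ring) and incomplete Payne equilibration. The fallback sets out from 4 and comes back at 9; it avoids both the benzylic epoxide and the Payne step. Nozaki–Hiyama–Kishi coupling of 4 with 3-methylbut-2-enal (CrCl2, NiCl2 cat., DMF, rt; the ketone is not attacked) gives the racemic allylic alcohol F6. Sharpless kinetic resolution (Ti(Oi-Pr)4, D-(−)-diisopropyl tartrate, t-BuOOH, 4 Å MS, CH2Cl2, −20 °C, run to about 55–60 % conversion) should consume the (S)-enantiomer as the erythro-epoxy alcohol F8 and leave the (R)-allylic alcohol F7. Epoxidation of F7 with mCPBA (NaHCO3, CH2Cl2, 0 °C), directed by the hydroxyl group under 1,3-allylic strain from the cis-methyl group, should give the threo-epoxy alcohol 9, now as an isolated compound. The fluoride half of step 7 (TBAF, THF) alone then closes the ring to 11.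

Step 5. The processes at risk are over-reduction of the hindered alkyne past the alkene, hydrogenation or isomerisation of the allyl ether on palladium, and Z-to-E isomerisation. The fallback sets out from 4 and 5 and comes back at 7; the Z-geometry is fixed before the C–C coupling so that no hydrogenation is needed. Rhodium-catalysed trans-hydroboration of 5 with pinacolborane ([Rh(cod)Cl]2, P(i-Pr)3, Et3N, cyclohexane, rt) gives the (Z)-alkenylboronate F9. Stereoretentive Suzuki–Miyaura coupling of F9 with 4 (PdCl2(dppf), K3PO4, THF–H2O, rt) gives 7 directly.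

Further compounds
F1 | step 6 | racemic cis-epoxide: 1-{2-(allyloxy)-4-[(tert-butyldimethylsilyl)oxy]-3-[(2R,3R)-3-(2-hydroxypropan-2-yl)oxiran-2-yl]phenyl}ethanone formed together with 8 (the enantiomer of 8 is shown) | CC(=O)c1ccc(O[Si](C)(C)C(C)(C)C)c([C@H]2O[C@H]2C(C)(C)O)c1OCC=C
F2 | step 6 | racemic Payne epoxy alcohol: 1-{2-(allyloxy)-4-[(tert-butyldimethylsilyl)oxy]-3-[(R)-[(2S)-3,3-dimethyloxiran-2-yl](hydroxy)methyl]phenyl}ethanone formed together with 9 (the enantiomer of 9 is shown; not isolated) | CC(=O)c1ccc(O[Si](C)(C)C(C)(C)C)c([C@@H](O)[C@@H]2OC2(C)C)c1OCC=C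
F3 | step 6 | racemic phenol epoxy alcohol: 1-{2-(allyloxy)-3-[(R)-[(2S)-3,3-dimethyloxiran-2-yl](hydroxy)methyl]-4-hydroxyphenyl}ethanone formed together with 10 (the enantiomer of 10 is shown; not isolated) | CC(=O)c1ccc(O)c([C@@H](O)[C@@H]2OC2(C)C)c1OCC=C
F4 | step 6 | racemic trans-diol: 1-[(2R,3R)-4-(allyloxy)-3-hydroxy-2-(2-hydroxypropan-2-yl)-2,3-dihydro-1-benzofuran-5-yl]ethanone formed together with 11 (the enantiomer of 11 is shown) | CC(C)(O)[C@@H]1Oc2ccc(C(C)=O)c(OCC=C)c2[C@H]1O
F5 | step 6 | (2S,3S)-5-acetyl-4-(allyloxy)-2-(2-hydroxypropan-2-yl)-2,3-dihydro-1-benzofuran-3-yl acetate | CC(C)(O)[C@H]1Oc2ccc(C(C)=O)c(OCC=C)c2[C@@H]1OC(C)=O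
F6 | step 7 | racemic 1-{2-(allyloxy)-4-[(tert-butyldimethylsilyl)oxy]-3-(1-hydroxy-3-methylbut-2-en-1-yl)phenyl}ethanone | CC(=O)c1ccc(O[Si](C)(C)C(C)(C)C)c(C(O)C=C(C)C)c1OCC=C
F7 | step 7 | 1-{2-(allyloxy)-4-[(tert-butyldimethylsilyl)oxy]-3-[(1R)-1-hydroxy-3-methylbut-2-en-1-yl]phenyl}ethanone | CC(=O)c1ccc(O[Si](C)(C)C(C)(C)C)c([C@H](O)C=C(C)C)c1OCC=C
F8 | step 7 | 1-{2-(allyloxy)-4-[(tert-butyldimethylsilyl)oxy]-3-[(R)-[(2R)-3,3-dimethyloxiran-2-yl](hydroxy)methyl]phenyl}ethanone (erythro, from the consumed enantiomer) | CC(=O)c1ccc(O[Si](C)(C)C(C)(C)C)c([C@@H](O)[C@H]2OC2(C)C)c1OCC=C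
F9 | step 5 | (3Z)-2-methyl-4-(4,4,5,5-tetramethyl-1,3,2-dioxaborolan-2-yl)but-3-en-2-ol | CC(C)(O)/C=C\B1OC(C)(C)C(C)(C)O1
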